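The butenolide is cut at C4–C5, C3–C2 and C2–O1 into an alkyne, an aldehyde and CO. In the lactone ring (O1, C2 carbonyl, C3, C4, C5), C3 and C4 bear identical benzyl groups, so the C3=C4 double bond can come from a symmetrical alkyne whose two ends are interchangeable. Copper-catalysed benzylation of 3-phenyl-1-propyne (1) with benzyl bromide (2) gives that precursor, 1,4-diphenylbut-2-yne (4). One nickel-mediated carbonylative (2+2+1) cycloaddition of 4 with phenylacetaldehyde (5) and CO (6) then builds the ring, the tetrasubstituted alkene and the C5 stereocentre at once, a chiral phosphine choosing the aldehyde face, and delivers (S)-maculalactone A (9).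

Key step: step 2

Assumption: the target is maculalactone A with the 5S configuration of the given structure; the sense of induction of the phospholane at nickel cannot be derived on paper, so the route is written with the antipode that gives the drawn configuration, the one for which a pilot run shows bonding to the Re face.

Step 1
Reactants: 1 3-phenyl-1-propyne; 2 benzyl bromide
Product: 4 1,4-diphenylbut-2-yne, via alkynylmagnesium bromide 3 (not isolated)
Conditions: EtMgBr (0.98 equiv), THF, 0 °C to rt; then CuBr·SMe2 (5 mol%), 2 (1.0 equiv), THF, 50 °C; aq. NH4Cl
Reagents that add atoms: none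
Why: Deprotonation of the terminal alkyne gives alkynyl Grignard reagent 3, and its copper-catalysed substitution on the benzylic bromide (copper-catalysed alkynyl Grignard alkylation) joins the alkyne carbon to the benzylic carbon without amine or alkoxide base, so the skipped, doubly benzylic alkyne should not isomerise to an allene; no stereocentre is formed.

Step 2
Reactants: 4 1,4-diphenylbut-2-yne; 5 phenylacetaldehyde; 6 carbon monoxide
Product: 9 (S)-maculalactone A, via oxanickelacyclopentene 7 (not isolated), via acylnickel alkoxide 8 (not isolated)
Conditions: Ni(cod)2 (1.05 equiv), trans-1,2,5-triphenylphospholane (1.05 equiv; ligand antipode chosen to give (S)-9), 4, toluene, 0 °C; 5 (1.1 equiv, freshly distilled) by syringe pump, 0 °C to rt; then CO (1 atm), −20 °C to rt, off-gas through an oxidising scrubber; neutral work-up, SiO2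
Reagents that add atoms: none
Why: Proposed new method: a stepwise, nickel-mediated intermolecular hetero-Pauson–Khand (2+2+1) assembly in which zerovalent nickel carrying one chiral phosphine couples alkyne 4 and the η2-bound aldehyde 5 oxidatively to the divalent oxanickelacyclopentene 7 (C4–C5 bond), CO inserts into the Ni–C3 vinyl bond to give the six-membered acyl alkoxide 8, and C2–O1 reductive elimination releases 9 while nickel leaves as Ni(CO)3(phosphine). The closest known reaction types are the nickel-catalysed enantioselective reductive coupling of alkynes with aldehydes, which runs through the same kind of metallacycle, the nickel-catalysed carbonylative (2+2+1) cycloaddition of imines with alkynes to unsaturated γ-lactams, and the intramolecular hetero-Pauson–Khand cyclisation of ynals under Ru3(CO)12 or Mo(CO)6; what is unproven is the intermolecular, ligand-controlled version with an enolisable aldehyde. The butenolide ring is closed by the C–O reductive elimination, that is by contraction of the six-membered nickelacycle 8 to the five-membered lactone with loss of the metal, and the alkyne π bond survives as the ring C3=C4 double bond. C5 is the only new stereocentre and is set in the oxidative cyclisation under reagent control: the twofold-symmetric phospholane on nickel differentiates the faces of the coordinated aldehyde so that C4 bonds to the Re face, which corresponds to 5S, and the centre is not exposed to base or acid afterwards. The step needs facial selectivity at the aldehyde and hetero- over homo-coupling but no regioselectivity, because the two identical benzyl-bearing alkyne carbons of 4 make both orientations the same; one nickel per alkyne and slow feeding of 5 keep free aldehyde and unbound alkyne low, which should hold back aldol, Tishchenko, decarbonylation and alkyne oligomerisation.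

Compound list
1 | 3-phenyl-1-propyne (prop-2-yn-1-ylbenzene) | C#CCc1ccccc1 | starting material
2 | benzyl bromide | BrCc1ccccc1 | starting material
3 | (3-phenylprop-1-yn-1-yl)magnesium bromide | Br[Mg]C#CCc1ccccc1 | intermediate
4 | 1,4-diphenylbut-2-yne | C(C#CCc1ccccc1)c1ccccc1 | intermediate
5 | phenylacetaldehyde | O=CCc1ccccc1 | starting material
6 | carbon monoxide | [C-]#[O+] | starting material
7 | (5S)-oxanickelacyclopentene of divalent nickel: five-membered ring Ni–O1–C5–C4=C3, benzyl on C3, C4 and C5, trans-1,2,5-triphenylphospholane on Ni (drawn as the monomer; the ligand, a single antipode, is drawn without stereodescriptors here and in 8) | O1[C@@H](Cc2ccccc2)C(Cc2ccccc2)=C(Cc2ccccc2)[Ni-]1[P+]1(c2ccccc2)C(c2ccccc2)CCC1c1ccccc1 | intermediate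
8 | (5S)-acylnickel alkoxide of divalent nickel: six-membered ring Ni–O1–C5–C4=C3–C2(=O), benzyl on C3, C4 and C5, same phospholane on Ni | O=C1C(Cc2ccccc2)=C(Cc2ccccc2)[C@H](Cc2ccccc2)O[Ni-]1[P+]1(c2ccccc2)C(c2ccccc2)CCC1c1ccccc1 | intermediate
9 | (S)-maculalactone A, (5S)-3,4,5-tribenzylfuran-2(5H)-one | O=C1O[C@@H](Cc2ccccc2)C(Cc2ccccc2)=C1Cc1ccccc1 | target

Total step count: 2
Longest linear sequence: 2 steps

Steps most likely to fail (the route has only two steps, so both are listed)

1. Step 2 (key step, beyond established chemistry).
- What may go wrong:
  - The hetero-coupling may lose to alkyne homocoupling, or to nickel-induced aldol, Tishchenko or decarbonylation consumption of the aldehyde.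
  - The nickel alkoxide may undergo β-hydride elimination before CO inserts.
  - CO may displace the partners and reverse the cyclisation.
  - The phosphine may discriminate the aldehyde faces poorly. A moderate enantiomeric excess would first be raised by recrystallisation or preparative chiral chromatography of 9.
- Fallback, known chemistry throughout, setting out from 4 (with 5) and returning at 9: alkyne 4 is converted with Ti(OiPr)4 and iPrMgCl (2 equiv) in Et2O at −78 to −50 °C into its (η2-alkyne)Ti(OiPr)2 complex. Aldehyde 5 is added at −78 °C and the resulting oxatitanacyclopentene is cleaved with I2, which should give racemic (Z)-3-benzyl-4-iodo-1,5-diphenylpent-3-en-2-ol F1, with iodine and the carbinol carbon cis. Dess–Martin periodinane (CH2Cl2, NaHCO3) should oxidise it to (Z)-3-benzyl-4-iodo-1,5-diphenylpent-3-en-2-one F2. Corey–Bakshi–Shibata reduction with the (R)-methyl oxazaborolidine ((R)-1-methyl-3,3-diphenyltetrahydro-1H,3H-pyrrolo[1,2-c][1,3,2]oxazaborole) and catecholborane in toluene at −78 °C should then give (2S,3Z)-3-benzyl-4-iodo-1,5-diphenylpent-3-en-2-ol F3, the tetrasubstituted alkenyl group acting as the large substituent. Cyclocarbonylation of F3 (PdCl2(PPh3)2 cat., CO 1 atm, NaHCO3, MeCN, 40 °C) closes C3–C2 and C2–O1 with retention at C5 and should give 9. The weak base is chosen to spare the C5–H.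

2. Step 1.
- What may go wrong: propargyl–allenyl isomerisation of 1, 3 or 4 under the organometallic conditions and Wurtz-type homocoupling of 2. Either would leave allene or diene impurities that bind zerovalent nickel and spoil step 2.
- Fallback, setting out from 2 and returning at 4 with no new compound on the way (F0): twofold Stille coupling of commercial bis(tributylstannyl)ethyne with 2 (2 equiv) under Pd(PPh3)4 (cat.) in toluene at 80 °C. This forms both benzyl–alkyne bonds under neutral, base-free conditions, after which tin residues are removed with aqueous KF.

Further compounds
F1 | step 2 | rac-(Z)-3-benzyl-4-iodo-1,5-diphenylpent-3-en-2-ol | OC(Cc1ccccc1)/C(Cc1ccccc1)=C(\I)Cc1ccccc1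
F2 | step 2 | (Z)-3-benzyl-4-iodo-1,5-diphenylpent-3-en-2-one | O=C(Cc1ccccc1)/C(Cc1ccccc1)=C(\I)Cc1ccccc1
F3 | step 2 | (2S,3Z)-3-benzyl-4-iodo-1,5-diphenylpent-3-en-2-ol | O[C@@H](Cc1ccccc1)/C(Cc1ccccc1)=C(\I)Cc1ccccc1
F0 | step 1 | none | none
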